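The disconnection on which everything rests is the C(sp2)–C(sp3) bond between C4 of the bromododecadienynyl chain (the (E)-enyne alkene carbon remote from the alkyne) and C5, the first CH2 of the hexamethylene tether. The key step is a one-pot hydroboration and B-alkyl Suzuki–Miyaura coupling: 9-BBN adds to the terminal alkene of (E)-1-bromoocta-1,7-diene, and the alkylborane is coupled with the (E)-iodoenyne carried by the trans-2,5-disubstituted oxolane ring. It exploits the enyne-conjugated C4–I bond, which undergoes oxidative addition far faster than the isolated C12–Br bond, so the bromovinyl terminus travels unprotected and both E alkenes are retained. The precursors are the iodoenyne 10 and the alkylborane 14.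

Key step: step 7

Remark: the target is planned as the trans-2,5-disubstituted oxolane with 2R,5S configuration; oct-1-en-7-yne, (E)-(2-bromoethenyl)trimethylsilane and both enantiomers of the bis(triflamide) ligand are taken as commercial.

Step 1
Reactants: 1 methyl 4-iodobutanoate; 2 pent-4-enal
Product: 4 methyl (5R)-5-hydroxynon-8-enoate, via bis(4-methoxy-4-oxobutyl)zinc 3 (not isolated)
Conditions: Et2Zn, CuI (cat.), neat, 55 °C, then Et2Zn and EtI removed in vacuo; Ti(OiPr)4, (1S,2S)-1,2-bis(trifluoromethanesulfonamido)cyclohexane (8 mol%), toluene, −20 °C; then 2; aq. NH4Cl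
Reagents that add atoms: none
Why: Copper-catalysed iodine–zinc exchange gives the ester-bearing dialkylzinc 3, and its Ti(OiPr)4/bis(triflamide)-catalysed asymmetric addition to the aldehyde (Knochel-type functionalised dialkylzinc addition) should set C5 as R by alkyl transfer to the Re face, the (1S,2S) ligand being chosen by analogy with the (1R,2R) ligand, which directs Si-face addition.

Step 2
Reactants: 4 methyl (5R)-5-hydroxynon-8-enoate
Product: 5 methyl 4-[(2R,5S)-5-(hydroxymethyl)oxolan-2-yl]butanoate
Conditions: Co(modp)2 (10 mol%; modp = 1-morpholinocarbamoyl-4,4-dimethyl-1,3-pentanedionate), O2 (1 atm), tBuOOH (10 mol%), iPrOH, 55 °C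
Reagents that add atoms: dioxygen, O=O
Why: The Mukaiyama cobalt-catalysed aerobic oxidative cyclisation of a pent-4-en-1-ol closes the oxolane by 5-exo attack of the cobalt-bound alkoxide on the alkene and should give the 2,5-trans ring with the high trans selectivity typical of this reaction, so the existing C2 centre sets C5 as S while the exocyclic radical is trapped by O2 and reduced to the primary alcohol.

Step 3
Reactants: 5 methyl 4-[(2R,5S)-5-(hydroxymethyl)oxolan-2-yl]butanoate
Product: 7 methyl 4-[(2R,5S)-5-ethynyloxolan-2-yl]butanoate, via aldehyde 6 (not isolated)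
Conditions: Dess–Martin periodinane, CH2Cl2, 0 °C to rt, filtration and concentration; then dimethyl (1-diazo-2-oxopropyl)phosphonate, K2CO3, MeOH, 0 °C to rt
Reagents that add atoms: dimethyl (1-diazo-2-oxopropyl)phosphonate, CC(=O)C(=[N+]=[N-])P(=O)(OC)OC
Why: Dess–Martin oxidation gives the α-alkoxy aldehyde, which is homologated at once by the Ohira–Bestmann variant of the Seyferth–Gilbert reaction under conditions mild enough to keep C5 from epimerising and degenerate for the methyl ester in methanol.

Step 4
Reactants: 7 methyl 4-[(2R,5S)-5-ethynyloxolan-2-yl]butanoate; 8 (E)-(2-bromoethenyl)trimethylsilane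
Product: 9 methyl 4-[(2R,5S)-5-[(E)-4-(trimethylsilyl)but-3-en-1-yn-1-yl]oxolan-2-yl]butanoate
Conditions: Pd(PPh3)4 (5 mol%), CuI (10 mol%), iPr2NH, THF, rt to 40 °C
Reagents that add atoms: none
Why: Sonogashira coupling of the terminal alkyne with the alkenyl bromide proceeds with retention of the E geometry and leaves the vinylsilane, ester and oxolane untouched.

Step 5
Reactants: 9 methyl 4-[(2R,5S)-5-[(E)-4-(trimethylsilyl)but-3-en-1-yn-1-yl]oxolan-2-yl]butanoate
Product: 10 methyl 4-[(2R,5S)-5-[(E)-4-iodobut-3-en-1-yn-1-yl]oxolan-2-yl]butanoate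
Conditions: N-iodosuccinimide, (CF3)2CHOH/CH2Cl2, 0 °C, dark; aq. Na2S2O3
Reagents that add atoms: N-iodosuccinimide, O=C1CCC(=O)N1I
Why: Electrophilic ipso-iododesilylation of the alkenylsilane (attack at the silicon-bearing carbon, β-silyl cation, loss of the silyl group) should replace SiMe3 by iodine with retention of the E geometry, as is usual for alkenylsilanes in this medium.

Step 6
Reactants: 11 oct-1-en-7-yne
Product: 13 (E)-1-bromoocta-1,7-diene, via alkenylzirconocene chloride 12 (not isolated)
Conditions: Cp2Zr(H)Cl (1.05 equiv), CH2Cl2, rt; then NBS, 0 °C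
Reagents that add atoms: N-bromosuccinimide, O=C1CCC(=O)N1Br
Why: Schwartz hydrozirconation adds Zr–H syn and anti-Markovnikov to the terminal alkyne much faster than to the terminal alkene, and bromination of the alkenyl–zirconium bond with NBS occurs with retention to give the E bromoalkene.

Step 7
Reactants: 13 (E)-1-bromoocta-1,7-diene; 10 methyl 4-[(2R,5S)-5-[(E)-4-iodobut-3-en-1-yn-1-yl]oxolan-2-yl]butanoate
Product: 15 Mutafran C, via B-alkyl-9-BBN borane 14 (not isolated)
Conditions: 9-BBN dimer, THF, 0 °C to rt; then 10, PdCl2(dppf)·CH2Cl2 (5 mol%), AsPh3 (10 mol%), Cs2CO3, DMF/H2O, rt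
Reagents that add atoms: none
Why: 9-BBN hydroborates the monosubstituted alkene of 13 anti-Markovnikov and ignores the electron-poor 1,2-disubstituted bromoalkene, giving the primary alkylborane 14. Zerovalent palladium then inserts into the enyne-conjugated C–I bond of 10, the base-activated borate transfers its primary alkyl group, and reductive elimination forms the C(sp2)–C(sp3) bond; the closest known reaction type is the B-alkyl Suzuki–Miyaura coupling of alkenyl iodides. No ring is closed and no stereocentre is formed, and both alkene geometries are retained because oxidative addition and reductive elimination are stereoretentive. The selectivity needed is C–I over C–Br, which the far faster oxidative addition of the conjugated alkenyl iodide at room temperature should secure, helped by stopping the reaction once 10 is consumed; the dppf/AsPh3 system is chosen to speed transmetalation. The methyl ester and the oxolane should be inert to aqueous Cs2CO3 at room temperature.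

Compound list
1 | methyl 4-iodobutanoate | COC(=O)CCCI | starting material
2 | pent-4-enal | C=CCCC=O | starting material
3 | bis(4-methoxy-4-oxobutyl)zinc | COC(=O)CCC[Zn]CCCC(=O)OC | intermediate
4 | methyl (5R)-5-hydroxynon-8-enoate | COC(=O)CCC[C@@H](O)CCC=C | intermediate
5 | methyl 4-[(2R,5S)-5-(hydroxymethyl)oxolan-2-yl]butanoate | COC(=O)CCC[C@@H]1CC[C@@H](CO)O1 | intermediate
6 | methyl 4-[(2R,5S)-5-formyloxolan-2-yl]butanoate | COC(=O)CCC[C@@H]1CC[C@@H](C=O)O1 | intermediate
7 | methyl 4-[(2R,5S)-5-ethynyloxolan-2-yl]butanoate | COC(=O)CCC[C@@H]1CC[C@@H](C#C)O1 | intermediate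
8 | (E)-(2-bromoethenyl)trimethylsilane | C[Si](C)(C)/C=C/Br | starting material
9 | methyl 4-[(2R,5S)-5-[(E)-4-(trimethylsilyl)but-3-en-1-yn-1-yl]oxolan-2-yl]butanoate | COC(=O)CCC[C@@H]1CC[C@@H](C#C/C=C/[Si](C)(C)C)O1 | intermediate
10 | methyl 4-[(2R,5S)-5-[(E)-4-iodobut-3-en-1-yn-1-yl]oxolan-2-yl]butanoate | COC(=O)CCC[C@@H]1CC[C@@H](C#C/C=C/I)O1 | intermediate
11 | oct-1-en-7-yne | C=CCCCCC#C | starting material
12 | chlorobis(cyclopentadienyl)[(E)-octa-1,7-dien-1-yl]zirconium | C=CCCCC/C=C/[Zr](Cl)(C1C=CC=C1)C1C=CC=C1 | intermediate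
13 | (E)-1-bromoocta-1,7-diene | C=CCCCC/C=C/Br | intermediate
14 | 9-[(E)-8-bromooct-7-en-1-yl]-9-borabicyclo[3.3.1]nonane | Br/C=C/CCCCCCB1C2CCCC1CCC2 | intermediate
15 | Mutafran C, methyl 4-[(2R,5S)-5-[(3E,11E)-12-bromododeca-3,11-dien-1-yn-1-yl]oxolan-2-yl]butanoate | COC(=O)CCC[C@@H]1CC[C@@H](C#C/C=C/CCCCCC/C=C/Br)O1 | target

Total step count: 7. Longest linear sequence: 6 (steps 1, 2, 3, 4, 5 and 7).

Steps most likely to fail

Step 7. The risk is competing oxidative addition of zerovalent palladium into the C–Br bond of borane 14 or of the product, which would lead to oligomerisation and over-coupling, together with protodeboronation of 14. The fallback masks the bromide as a vinylsilane during the coupling; it sets out from 13 and 10 and comes back at 15. Bromine–lithium exchange on 13 (tBuLi, Et2O, −78 °C) should give (E)-octa-1,7-dien-1-yllithium F1, which is trapped with Me3SiCl to give (E)-trimethyl(octa-1,7-dien-1-yl)silane F2 with retention. 9-BBN then adds to the terminal alkene to give 9-[(E)-8-(trimethylsilyl)oct-7-en-1-yl]-9-borabicyclo[3.3.1]nonane F3, which is coupled with 10 under the conditions of step 7 to give methyl 4-[(2R,5S)-5-[(3E,11E)-12-(trimethylsilyl)dododeca-free name: 12-(trimethylsilyl)dodeca-3,11-dien-1-yn-1-yl]oxolan-2-yl]butanoate F4. Ipso-bromodesilylation of F4 (NBS, MeCN, 0 °C) with retention should then give 15.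

Step 5. The risk is sluggish ipso-substitution, because the alkynyl group destabilises the β-silyl cation, with erosion of the E geometry through addition–elimination or competing iodination of the enyne. The fallback builds the iodoalkene by hydrometalation instead; it sets out from 7 and comes back at 10. Cadiot–Chodkiewicz coupling of 7 with (bromoethynyl)triisopropylsilane (CuCl, NH2OH·HCl, nBuNH2, CH2Cl2/H2O, 0 °C) should give methyl 4-[(2R,5S)-5-[4-(triisopropylsilyl)buta-1,3-diyn-1-yl]oxolan-2-yl]butanoate F5. Desilylation (TBAF, AcOH, THF, 0 °C) gives methyl 4-[(2R,5S)-5-(buta-1,3-diyn-1-yl)oxolan-2-yl]butanoate F6. Hydrozirconation of the terminal alkyne of F6 (Cp2Zr(H)Cl, THF, rt) gives the (E)-enynylzirconocene chloride F7, and iodinolysis (I2, 0 °C) gives 10 with retention.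

Step 1. The risk is incomplete enantioface control in the alkyl transfer, and lactonisation or transesterification of the δ-hydroxy ester in the presence of Ti(OiPr)4. The fallback takes the stereocentre from the chiral pool; it sets out from no numbered compound but from commercial (S)-2-(but-3-en-1-yl)oxirane (C=CCC[C@H]1CO1) and methyl propiolate, which replace 1 and 2, and it comes back at 5. Methyl propiolate is lithiated (nBuLi, THF, −78 °C) to lithium 3-methoxy-3-oxoprop-1-yn-1-ide F8, which opens the epoxide at its CH2 terminus (BF3·OEt2, −78 °C) to give methyl (5S)-5-hydroxynon-8-en-2-ynoate F9; this alkynoate cannot lactonise. The cobalt-catalysed aerobic cyclisation under the conditions of step 2 should then give methyl 4-[(2S,5S)-5-(hydroxymethyl)oxolan-2-yl]but-2-ynoate F10, and hydrogenation of the alkyne (H2, Pd/C, EtOAc) gives 5.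

Further compounds
F1 | step 7 | (E)-octa-1,7-dien-1-yllithium | [Li]/C=C/CCCCC=C
F2 | step 7 | (E)-trimethyl(octa-1,7-dien-1-yl)silane | C=CCCCC/C=C/[Si](C)(C)C
F3 | step 7 | 9-[(E)-8-(trimethylsilyl)oct-7-en-1-yl]-9-borabicyclo[3.3.1]nonane | C[Si](C)(C)/C=C/CCCCCCB1C2CCCC1CCC2
F4 | step 7 | methyl 4-[(2R,5S)-5-[(3E,11E)-12-(trimethylsilyl)dodeca-3,11-dien-1-yn-1-yl]oxolan-2-yl]butanoate | COC(=O)CCC[C@@H]1CC[C@@H](C#C/C=C/CCCCCC/C=C/[Si](C)(C)C)O1
F5 | step 5 | methyl 4-[(2R,5S)-5-[4-(triisopropylsilyl)buta-1,3-diyn-1-yl]oxolan-2-yl]butanoate | COC(=O)CCC[C@@H]1CC[C@@H](C#CC#C[Si](C(C)C)(C(C)C)C(C)C)O1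
F6 | step 5 | methyl 4-[(2R,5S)-5-(buta-1,3-diyn-1-yl)oxolan-2-yl]butanoate | COC(=O)CCC[C@@H]1CC[C@@H](C#CC#C)O1
F7 | step 5 | chlorobis(cyclopentadienyl)[(E)-4-[(2S,5R)-5-(4-methoxy-4-oxobutyl)oxolan-2-yl]but-1-en-3-yn-1-yl]zirconium | COC(=O)CCC[C@@H]1CC[C@@H](C#C/C=C/[Zr](Cl)(C2C=CC=C2)C3C=CC=C3)O1
F8 | step 1 | lithium 3-methoxy-3-oxoprop-1-yn-1-ide | [Li]C#CC(=O)OC
F9 | step 1 | methyl (5S)-5-hydroxynon-8-en-2-ynoate | COC(=O)C#CC[C@@H](O)CCC=C
F10 | step 1 | methyl 4-[(2S,5S)-5-(hydroxymethyl)oxolan-2-yl]but-2-ynoate | COC(=O)C#CC[C@@H]1CC[C@@H](CO)O1
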